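(The runs were computed with constants of no real substance; the scatter is artificial.)

In the early minutes of the zeta run, watch the sum of starting material and target: at 6.00 min the readings 68.8% and 26.4% leave 4.80% unaccounted for.

common to all: gas phase 8.5 mM (held)

| charge | starting material | free catalyst | remark | time |
|---|---|---|---|---|
| zeta | 0.11 M | 0.2 mol% | run made earlier |  |
| north-east | 0.30 M | 0.12 mol% |  | 30 min |
| south | 0.40 M | 0.8 mol% |  | 30 min |
| south-west | 0.10 M | 0.2 mol% |  | 30 min |
| north-west | 0.10 M | 0.8 mol% |  | 30 min |
| south-east | 0.30 M | 0.05 mol% |  | 30 min |

- zeta (time / min: target / %, starting material / %): 0.500: 2.9, 97.2; 0.833: 4.8, 95.6; 1.33: 7.4, 93.1; 2.00: 10.7, 88.6; 4.00: 19.1, 78.0; 6.00: 26.4, 68.8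

(standard deviation of a reading: 0.3 percentage points)

- what was read earlier has a scatter of 0.3 percentage points, one standard deviation
- at the start none of the gas phase is in solution
- no earlier run changes the charge of free catalyst; that part of a forecast is a guess

- the flasks put in order of amount of target, in percent of the starting material charged, best first, at 30 min (north-east / south / south-west / north-west / south-east)
- the amount of target, in percent of the starting material charged of the flask you put first, at 30 min
- the amount of target, in percent of the starting material charged of the flask you put last, at 30 min

What eats the target? My own guess, which no run tests, is a step without catalyst that uses up one starting material and one target. Then starting material lost is made plus eaten, and target gained is made minus eaten, so on these readings making ran 12.0 times faster than eating over the zeta run. Target climbed nearly straight from nothing, so its mean share was about 13.2%.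

Making follows the catalyst and eating follows the target, so their ratio falls as target rises. It reaches one at the break-even share B, the share of target at which it is eaten as fast as it is made, 158% in the zeta run. This is a selectivity factor in the form of a share, and a reading resting on a small difference. It stands above the whole charge, so it is a yardstick of how far making leads eating, not a level the zeta run can reach. Starting material cancels from the ratio, so I scale B with the catalyst loading, a guess that no run tests.

Which flask leads? B is 634% for north-west and south, which it can't part, 158% for south-west, 95.0% for north-east and 39.6% for south-east, so that is my order, with north-west set ahead of south as a plain choice.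

How much? For north-west I reckon from the zeta slope, scaled by catalyst concentration, a half-life of starting material near 3.43 min, and 30 min is far longer. With unchanged catalyst, conversion taken as complete, and the mean share taken as half of the end share y, y = (B − mean)/(B + mean) gives 87.1%. On the same unchanged catalyst, I expect south-east to stay below its B.

The forecast differs: south-east > south-west > north-east > north-west > south, top 39%, low 0.1%, on the ground that “both rates scale with absolute catalyst concentration”.

The flasks give north-west > south > south-west > north-east > south-east, with 85.6% first and 25.2% last.

    gas phase ⇌ dissolved gas, rate k1*(csat - [dissolved gas]) (kL = 39.0 min⁻¹)
    starting material + dissolved gas + free catalyst → free catalyst + target (k = 33000 M⁻² min⁻¹)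
    free catalyst → spent catalyst (k = 0.0170 min⁻¹)
    starting material + target → side product (k = 0.340 M⁻¹ min⁻¹)

North-west holds 85.6% against the reckoned 87.1%. The neighbouring flask is north-west with 0.48 mol% of free catalyst. Its B is 380%, and the same reckoning gives 80.8% target. At 30.0 min that flask holds 76.5% target, with 2.34% starting material left.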